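## The problem

The target is a C24 acid, numbered here from the carboxyl carbon C1. A 2,5-disubstituted tetrahydrofuran (ring O, C7–C10) is joined through the C6–C7 single bond to a 3,6-disubstituted 1,2-dioxane (O–O, C3–C6). C3 carries the acetic acid arm; C10 carries a fourteen-carbon chain with a (17Z,19E)-diene and a terminal C23=C24 alkene.

There are four stereocentres: 3R, 6R, 7S and 10R. The tetrahydrofuran is 2,5-trans, the dioxane is 3,6-trans, and the oxygens on C6 and C7 are erythro. C7 is the natural control element: it can direct C10 across the five-membered ring and C6 through chelation of an adjacent carbonyl. C3 lies 1,4 to C6 with no rigid relay and has to be set by a reagent.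

The O–O bond will not survive hydrogenation, stannane radicals, hot phosphines or strong base, and a β-peroxy carbonyl can lose the peroxide by elimination. The peroxide therefore has to come late, and C1 has to stay at the alcohol level until the ring is closed. The diene and the terminal alkene forbid hydrogenation, metathesis and radical steps once they are in place. That fixes the order: tetrahydrofuran first, chain second, peroxide last.

The feature that opens the route is that C10 bears both the ring oxygen and a carbon chain, while C7 bears the same oxygen. An allyl group parked on the C7 ether oxygen can be passed to C10 in the same step that closes the O–C10 bond, with the existing C7 centre deciding the face.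

## Retrosynthesis

**C1 oxidation level.** Acid 37 is traced to alcohol 35 and its silyl ether 34; no skeletal bond is cut. A C1 carbonyl β to a C3 leaving group would eliminate during peroxide closure, so C1 stays an ether until the dioxane exists. The forward steps must be a non-basic desilylation and an alcohol-to-acid oxidation (through aldehyde 36) that leave the O–O bond and the three alkenes alone.

**Dioxane.** Both C–O bonds of the peroxide (O–C3 and O–C6) are cut, leading to bis-mesylate 32 and diol 31. The O–O unit is delivered intact by two displacements, passing through hydroperoxide 33. The neighbouring cut, conjugate addition of a C6 hydroperoxide to a C2=C3 enoate, would require an intermolecular substitution at the hindered C6 and would leave C3 to thermodynamic control. Here the intermolecular event falls on the unhindered C3 and the C6 bond forms by six-membered ring closure. The precursor 31 is acyclic, peroxide-free and has the (3S,6S) configuration, since both centres invert.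

**C5–C6.** Diol 31 comes from adduct 30, which is cut between C5 and C6 into aldehyde 22 and Grignard reagent 29 (from bromide 28). Cuts at C4–C5 or alkyne-based unions would need a hydrogenation, which the diene forbids. The forward addition must be threo-selective (6S), which a magnesium chelate between the aldehyde and the ring oxygen of 22 should provide.

**C1–C5 fragment.** Bromide 28 is traced through alcohol 27 (ozonolysis, via 26) and silyl ether 25 to homoallylic alcohol 24, which is cut at C3–C4 into achiral aldehyde 23. C3 has no neighbour to lean on, so a reagent-controlled allylboration sets it.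

**C17=C18.** Aldehyde 22 comes from alcohol 21 and silyl ether 20. The Z alkene of 20 is cut into phosphonium salt 16 (ylide 19) and dienal 18, itself a two-carbon homologue of pent-4-enal 17. Cutting the Z bond is preferred to cutting C18–C19 because a non-stabilised ylide and an enal give Z directly, while the E bond arrives ready-made in 18.

**C12–C13.** Salt 16 is traced through bromide 15 and alkene 14 to allyl tetrahydrofuran 12 and 6-bromohex-1-ene 13. The allyl group left by the key step supplies C11, C12 and a sacrificial carbon; cross-metathesis adds C13–C17 together with the leaving group. The forward steps are a statistical cross-metathesis and a hydrogenation that spares the C–Br bond.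

**C9 deoxygenation.** Compound 12 comes from ketone 9 through alcohol 10 and thiocarbonyl derivative 11. These three steps are the price of the key step, which needs the C9 carbonyl to carry the diazo group.

**Key disconnection.** Ketone 9 is cut at O–C10 and C10–C11, through oxonium ylide 8, back to diazoketone 7. The alternative at this point, allylation of a C10 oxocarbenium ion, has only a weak facial bias from C7. The ylide shift relays C7 to C10 through a tight five-membered transition state. The precursor 7 is acyclic with one stereocentre.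

**Chiral pool.** Diazoketone 7 comes from acid 5 (via anhydride 6), ester 4, alcohol 3 and diol 2, all from dimethyl L-malate 1. The four malate carbons become C6–C9, the malate hydroxyl becomes the ring oxygen, and C10 is added as the diazo carbon.

## Roads not taken

**Alternative 1:** The cut is the two C–O bonds of the dioxane at the last skeletal stage. In the forward step, hydroperoxide anion displaces the C3 mesylate of bis-mesylate A2, and the new hydroperoxide closes on C6 to give A1.
- Merits: the peroxide arrives intact and late, and both ring centres follow stereospecifically from a 1,4-diol.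
- Weak points: secondary sulfonates give modest yields, elimination and base-induced peroxide fragmentation compete, and the idea says nothing about how the 2,5-trans tetrahydrofuran is made.
- Comparison: as a peroxide tactic it is as good as anything available, and the present plan uses exactly this closure as step 24 (A2 is 32, A1 is 34). As a governing strategy it is narrower; the present plan adds a controlled answer for C10.

**Alternative 2:** The cut is a temporary C4=C5 alkene, made after tying the C3 and C6 oxygens through a diisopropylsilylene in diene A4. Ring-closing metathesis with (H2IMes)(PCy3)Cl2Ru=CHPh gives the seven-membered silylene A3.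
- Merits: the two halves are joined at sp2 carbons by a reliable reaction, each carbinol centre is fixed beforehand in a small allylic alcohol, and no chiral sp3 organometallic is needed.
- Weak points: the C6 allylic alcohol still needs a diastereoselective addition to a tetrahydrofuran aldehyde. The mixed silylene of two different secondary alcohols must be built stepwise. The ring alkene must be hydrogenated, so the diene can only be installed afterwards, with the diol protected through phosphonium formation and Wittig reaction. Silicon cannot be exchanged for O–O directly, so the silylene must be removed and the sequence of alternative 1 follows anyway.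
- Comparison: in fragment simplicity and robustness of the union it is better than the Grignard addition of 29 to 22. The present plan sets against this a much shorter path from union to peroxide (two steps) and no hydrogenation after the polyene exists.

**Alternative 3:** The cut is a C3=C10 ring alkene, so that C3–C10 comes from cycloocta-1,5-diene A7. Ozonolysis of the trans-diol monosilyl ether A6 gives a dialdehyde whose C7 hydroxyl closes on C10, leaving lactol A5 with a free C3 aldehyde.
- Merits: eight contiguous carbons from a commodity diene, both termini differentiated in one operation, and the threo C6/C7 relationship built in by trans-opening on the ring.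
- Weak points: C10 arrives as a lactol with no configuration, so the 2,5-trans relationship depends on a later substitution at a 5-substituted oxocarbenium ion with weak facial bias. The C3 aldehyde needs a reagent-controlled two-carbon extension. Absolute configuration requires an enantioselective desymmetrisation or a resolution.
- Comparison: it is better in step economy to the C3–C10 core and in C6 control. The present plan sets against this a secure trans tetrahydrofuran from the ylide shift and absolute configuration taken from L-malate.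

Key step: step 6

Remark on the chemistry: the C9 carbinol centre of 10 and 11 and the C12=C13 geometry of 14 are removed in later steps, so they are drawn without configuration.

## Route

Step 1
Reactants: 1 dimethyl (2S)-2-hydroxybutanedioate (dimethyl L-malate)
Product: 2 methyl (3S)-3,4-dihydroxybutanoate
Conditions: BH3·SMe2, NaBH4 (5 mol %), THF, 0 °C to rt; MeOH quench
Reagents that add atoms: none
Why: Hydroxyl-directed borane reduction: the alkoxyborane formed at the C2 hydroxyl delivers hydride through a five-membered chelate to the adjacent ester only, and the stereocentre is not touched.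

Step 2
Reactants: 2 methyl (3S)-3,4-dihydroxybutanoate
Product: 3 methyl (3S)-4-{[tert-butyl(diphenyl)silyl]oxy}-3-hydroxybutanoate
Conditions: TBDPSCl, imidazole, CH2Cl2, 0 °C
Reagents that add atoms: tert-butyl(chloro)diphenylsilane, CC(C)(C)[Si](Cl)(c1ccccc1)c1ccccc1
Why: Selective silylation; the bulky silyl chloride should react at the primary hydroxyl only.

Step 3
Reactants: 3 methyl (3S)-4-{[tert-butyl(diphenyl)silyl]oxy}-3-hydroxybutanoate
Product: 4 methyl (3S)-3-(allyloxy)-4-{[tert-butyl(diphenyl)silyl]oxy}butanoate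
Conditions: allyl 2,2,2-trichloroacetimidate, TfOH (cat.), cyclohexane/CH2Cl2, rt
Reagents that add atoms: allyl 2,2,2-trichloroacetimidate, C=CCOC(=N)C(Cl)(Cl)Cl
Why: Acid-catalysed imidate O-alkylation; it avoids the alkoxide that would trigger β-elimination or silyl migration in this β-hydroxy ester, and the C–O bond of the stereocentre is not broken.

Step 4
Reactants: 4 methyl (3S)-3-(allyloxy)-4-{[tert-butyl(diphenyl)silyl]oxy}butanoate
Product: 5 (3S)-3-(allyloxy)-4-{[tert-butyl(diphenyl)silyl]oxy}butanoic acid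
Conditions: LiOH, THF/H2O, 0 °C to rt; then 1 M HCl to pH 3
Reagents that add atoms: lithium hydroxide, [Li+].[OH-]
Why: Ester saponification; at low temperature the β-alkoxy carboxylate should not eliminate and the silyl ether is stable to LiOH.

Step 5
Reactants: 5 (3S)-3-(allyloxy)-4-{[tert-butyl(diphenyl)silyl]oxy}butanoic acid
Product: 7 (4S)-4-(allyloxy)-5-{[tert-butyl(diphenyl)silyl]oxy}-1-diazopentan-2-one, via mixed isobutyl carbonic anhydride 6 (not isolated)
Conditions: i-BuOCOCl, Et3N, Et2O, −20 °C; then CH2N2, Et2O, 0 °C to rt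
Reagents that add atoms: diazomethane, C=[N+]=[N-]; isobutyl chloroformate, CC(C)COC(Cl)=O (its atoms stay in 6 only)
Why: Acylation of diazomethane by a mixed anhydride (first stage of the Arndt–Eistert sequence); the neutral conditions spare the silyl and allyl ethers and add C10.

Step 6
Reactants: 7 (4S)-4-(allyloxy)-5-{[tert-butyl(diphenyl)silyl]oxy}-1-diazopentan-2-one
Product: 9 (2R,5S)-2-allyl-5-({[tert-butyl(diphenyl)silyl]oxy}methyl)oxolan-3-one, via cyclic oxonium ylide 8 (not isolated)
Conditions: Cu(acac)2 (5 mol %), THF, reflux, slow addition of 7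
Reagents that add atoms: none
Why: Cu(acac)2, a divalent copper complex, decomposes the diazo group with loss of N2 to an electrophilic copper-bound carbene at C10; a lone pair of the C7 allyl ether oxygen attacks it and closes the five-membered ring through O–C10 (heteroatom attack on the carbenoid carbon), giving oxonium ylide 8. The ylide then undergoes a concerted suprafacial [2,3]-sigmatropic shift through a five-membered envelope transition state, breaking O–CH2 and forming C10–C11 with allylic transposition. The closest known reaction type is the copper-catalysed tandem oxonium ylide formation and [2,3]-rearrangement of allyl ether diazoketones to trans-2,5-disubstituted tetrahydrofuran-3-ones. The new centre C10 is controlled by C7: the silyloxymethyl group sits pseudoequatorial, the allyl group on the pyramidal oxonium oxygen lies anti to it and is delivered to C10 on its own face, so C10 should form R and the ring 2,5-trans. The step needs chemoselectivity for ylide formation over carbenoid C–H insertion at C6 and alkene cyclopropanation, which the copper catalyst and the 1,5-placement of the ether oxygen secure, and a [2,3]- over a [1,2]-shift, which the allyl group secures. Slow addition keeps the carbenoid concentration low and suppresses dimerisation.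

Step 7
Reactants: 9 (2R,5S)-2-allyl-5-({[tert-butyl(diphenyl)silyl]oxy}methyl)oxolan-3-one
Product: 10 (2R,5S)-2-allyl-5-({[tert-butyl(diphenyl)silyl]oxy}methyl)oxolan-3-ol (C3 epimers of the ring)
Conditions: NaBH4, MeOH, 0 °C
Reagents that add atoms: none
Why: Borohydride reduction of the ketone; prompt reduction removes the risk of epimerising C10, and the new carbinol centre is deleted in step 9, so either epimer serves.

Step 8
Reactants: 10 (2R,5S)-2-allyl-5-({[tert-butyl(diphenyl)silyl]oxy}methyl)oxolan-3-ol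
Product: 11 O-[(2R,5S)-2-allyl-5-({[tert-butyl(diphenyl)silyl]oxy}methyl)oxolan-3-yl] 1H-imidazole-1-carbothioate
Conditions: 1,1'-thiocarbonyldiimidazole, DMAP (cat.), ClCH2CH2Cl, 70 °C
Reagents that add atoms: 1,1'-thiocarbonyldiimidazole, S=C(n1ccnc1)n1ccnc1
Why: Thioacylation of the secondary alcohol under neutral conditions, the first stage of a Barton–McCombie deoxygenation.

Step 9
Reactants: 11 O-[(2R,5S)-2-allyl-5-({[tert-butyl(diphenyl)silyl]oxy}methyl)oxolan-3-yl] 1H-imidazole-1-carbothioate
Product: 12 tert-butyl{[(2S,5S)-5-allyloxolan-2-yl]methoxy}diphenylsilane (2,5-trans)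
Conditions: Bu3SnH, AIBN (cat.), toluene, 110 °C
Reagents that add atoms: none
Why: Barton–McCombie radical deoxygenation; the C9 radical is a but-3-enyl radical with respect to the allyl alkene and has no productive cyclisation, and C7 and C10 are not radical centres.

Step 10
Reactants: 12 tert-butyl{[(2S,5S)-5-allyloxolan-2-yl]methoxy}diphenylsilane; 13 6-bromohex-1-ene
Product: 14 {[(2S,5S)-5-(7-bromohept-2-en-1-yl)oxolan-2-yl]methoxy}(tert-butyl)diphenylsilane (E/Z mixture)
Conditions: 13 (4 equiv), second-generation Grubbs catalyst (H2IMes)(PCy3)Cl2Ru=CHPh (5 mol %), CH2Cl2, 40 °C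
Reagents that add atoms: none
Why: Olefin cross-metathesis between two unhindered terminal alkenes; an excess of the cheap partner should drive 12 to the cross product, and the alkene geometry is irrelevant.

Step 11
Reactants: 14 {[(2S,5S)-5-(7-bromohept-2-en-1-yl)oxolan-2-yl]methoxy}(tert-butyl)diphenylsilane
Product: 15 {[(2S,5R)-5-(7-bromoheptyl)oxolan-2-yl]methoxy}(tert-butyl)diphenylsilane
Conditions: H2 (1 atm), PtO2 (cat.), EtOAc, rt
Reagents that add atoms: none
Why: Catalytic hydrogenation; under neutral conditions a disubstituted alkene should be reduced far faster than a primary C–Br bond is cleaved.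

Step 12
Reactants: 15 {[(2S,5R)-5-(7-bromoheptyl)oxolan-2-yl]methoxy}(tert-butyl)diphenylsilane
Product: 16 {7-[(2R,5S)-5-({[tert-butyl(diphenyl)silyl]oxy}methyl)oxolan-2-yl]heptyl}triphenylphosphonium bromide
Conditions: PPh3, MeCN, 82 °C
Reagents that add atoms: triphenylphosphine, c1ccccc1P(c1ccccc1)c1ccccc1
Why: SN2 quaternisation of a primary bromide, giving the C17 phosphonium salt.

Step 13
Reactants: 17 pent-4-enal
Product: 18 (2E)-hepta-2,6-dienal
Conditions: Ph3P=CHCHO (0.9 equiv), toluene, 80 °C
Reagents that add atoms: (triphenylphosphoranylidene)acetaldehyde, O=CC=P(c1ccccc1)(c1ccccc1)c1ccccc1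
Why: Wittig reaction of a stabilised ylide, which should give the E enal; a slight deficit of ylide limits a second homologation.

Step 14
Reactants: 16 {7-[(2R,5S)-5-({[tert-butyl(diphenyl)silyl]oxy}methyl)oxolan-2-yl]heptyl}triphenylphosphonium bromide; 18 (2E)-hepta-2,6-dienal
Product: 20 tert-butyl({(2S,5R)-5-[(7Z,9E)-tetradeca-7,9,13-trien-1-yl]oxolan-2-yl}methoxy)diphenylsilane, via phosphorus ylide 19 (not isolated)
Conditions: NaN(SiMe3)2, THF, −78 to 0 °C; then 18, −78 °C to rt
Reagents that add atoms: none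
Why: Salt-free Wittig reaction of a non-stabilised ylide with an enal; kinetic formation of the cis-oxaphosphetane should give the Z C17=C18 bond, while the E C19=C20 bond is carried unchanged from 18.

Step 15
Reactants: 20 tert-butyl({(2S,5R)-5-[(7Z,9E)-tetradeca-7,9,13-trien-1-yl]oxolan-2-yl}methoxy)diphenylsilane
Product: 21 {(2S,5R)-5-[(7Z,9E)-tetradeca-7,9,13-trien-1-yl]oxolan-2-yl}methanol
Conditions: Bu4NF, THF, rt
Reagents that add atoms: none
Why: Fluoride desilylation; the polyene and the ring are inert to fluoride.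

Step 16
Reactants: 21 {(2S,5R)-5-[(7Z,9E)-tetradeca-7,9,13-trien-1-yl]oxolan-2-yl}methanol
Product: 22 (2S,5R)-5-[(7Z,9E)-tetradeca-7,9,13-trien-1-yl]oxolane-2-carbaldehyde
Conditions: Dess–Martin periodinane, NaHCO3, CH2Cl2, 0 °C to rt; used crude
Reagents that add atoms: none
Why: Dess–Martin oxidation under buffered conditions, which should not epimerise the α-alkoxy aldehyde at C7 or touch the alkenes.

Step 17
Reactants: 23 3-{[tert-butyl(dimethyl)silyl]oxy}propanal
Product: 24 (3S)-1-{[tert-butyl(dimethyl)silyl]oxy}hex-5-en-3-ol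
Conditions: (−)-Ipc2B(allyl), Et2O, −78 °C; then NaOH, H2O2, rt
Reagents that add atoms: (−)-B-allyldiisopinocampheylborane (from (+)-α-pinene), C=CCB(C1CC2CC(C1C)C2(C)C)C1CC2CC(C1C)C2(C)C
Why: Brown asymmetric allylboration; the reagent derived from (+)-α-pinene delivers allyl to the si face through a chair six-membered transition state, which should set C3 as S.

Step 18
Reactants: 24 (3S)-1-{[tert-butyl(dimethyl)silyl]oxy}hex-5-en-3-ol
Product: 25 tert-butyldimethyl{[(3S)-3-(triethylsilyloxy)hex-5-en-1-yl]oxy}silane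
Conditions: Et3SiCl, imidazole, CH2Cl2, 0 °C
Reagents that add atoms: chlorotriethylsilane, CC[Si](Cl)(CC)CC
Why: Silylation of the secondary alcohol with a group that can later be removed in the presence of the primary tert-butyldimethylsilyl ether.

Step 19
Reactants: 25 tert-butyldimethyl{[(3S)-3-(triethylsilyloxy)hex-5-en-1-yl]oxy}silane
Product: 27 (3S)-5-{[tert-butyl(dimethyl)silyl]oxy}-3-(triethylsilyloxy)pentan-1-ol, via ozonide 26 (not isolated)
Conditions: O3, CH2Cl2, −78 °C; then NaBH4, EtOH, −78 °C to rt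
Reagents that add atoms: ozone, [O-][O+]=O
Why: Ozonolysis with reductive work-up removes the terminal carbon and gives the C5 alcohol; both silyl ethers are stable to ozone and borohydride.

Step 20
Reactants: 27 (3S)-5-{[tert-butyl(dimethyl)silyl]oxy}-3-(triethylsilyloxy)pentan-1-ol
Product: 28 (3R)-1-bromo-5-{[tert-butyl(dimethyl)silyl]oxy}-3-(triethylsilyloxy)pentane
Conditions: CBr4, PPh3, imidazole, CH2Cl2, 0 °C
Reagents that add atoms: tetrabromomethane, BrC(Br)(Br)Br
Why: Appel bromination of a primary alcohol; imidazole buffers traces of HBr, and the descriptor at C3 changes only because the priorities change.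

Step 21
Reactants: 22 (2S,5R)-5-[(7Z,9E)-tetradeca-7,9,13-trien-1-yl]oxolane-2-carbaldehyde; 28 (3R)-1-bromo-5-{[tert-butyl(dimethyl)silyl]oxy}-3-(triethylsilyloxy)pentane
Product: 30 (1S,4S)-6-{[tert-butyl(dimethyl)silyl]oxy}-1-{(2S,5R)-5-[(7Z,9E)-tetradeca-7,9,13-trien-1-yl]oxolan-2-yl}-4-(triethylsilyloxy)hexan-1-ol, via Grignard reagent 29 (not isolated)
Conditions: 28, Mg, BrCH2CH2Br (cat.), Et2O, 35 °C; then added to 22, MgBr2·OEt2, CH2Cl2, −78 °C
Reagents that add atoms: none
Why: Chelation-controlled (Cram chelate) Grignard addition to an α-alkoxy aldehyde; magnesium bridges the carbonyl and ring oxygens and the nucleophile attacks the face away from the C8 methylene, which should give the threo (6S) carbinol.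

Step 22
Reactants: 30 (1S,4S)-6-{[tert-butyl(dimethyl)silyl]oxy}-1-{(2S,5R)-5-[(7Z,9E)-tetradeca-7,9,13-trien-1-yl]oxolan-2-yl}-4-(triethylsilyloxy)hexan-1-ol
Product: 31 (1S,4S)-6-{[tert-butyl(dimethyl)silyl]oxy}-1-{(2S,5R)-5-[(7Z,9E)-tetradeca-7,9,13-trien-1-yl]oxolan-2-yl}hexane-1,4-diol
Conditions: PPTS (cat.), MeOH/CH2Cl2, 0 °C
Reagents that add atoms: none
Why: Selective acid-catalysed methanolysis; the triethylsilyl ether is far more labile than the tert-butyldimethylsilyl ether, and the diene tolerates this mild acid.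

Step 23
Reactants: 31 (1S,4S)-6-{[tert-butyl(dimethyl)silyl]oxy}-1-{(2S,5R)-5-[(7Z,9E)-tetradeca-7,9,13-trien-1-yl]oxolan-2-yl}hexane-1,4-diol
Product: 32 (1S,4S)-6-{[tert-butyl(dimethyl)silyl]oxy}-1-{(2S,5R)-5-[(7Z,9E)-tetradeca-7,9,13-trien-1-yl]oxolan-2-yl}hexane-1,4-diyl dimethanesulfonate
Conditions: MsCl, Et3N, DMAP (cat.), CH2Cl2, 0 °C
Reagents that add atoms: methanesulfonyl chloride, CS(=O)(=O)Cl
Why: O-sulfonylation of both secondary alcohols with retention, since no C–O bond is broken.

Step 24
Reactants: 32 (1S,4S)-6-{[tert-butyl(dimethyl)silyl]oxy}-1-{(2S,5R)-5-[(7Z,9E)-tetradeca-7,9,13-trien-1-yl]oxolan-2-yl}hexane-1,4-diyl dimethanesulfonate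
Product: 34 tert-butyldimethyl(2-{(3R,6R)-6-[(2S,5R)-5-[(7Z,9E)-tetradeca-7,9,13-trien-1-yl]oxolan-2-yl]-1,2-dioxan-3-yl}ethoxy)silane, via hydroperoxy mesylate 33 (not isolated)
Conditions: H2O2 (50% aq, excess), KOH, MeOH/THF, 0 °C to rt
Reagents that add atoms: hydrogen peroxide, OO
Why: Double SN2 displacement of a 1,4-bis-sulfonate by hydrogen peroxide, the classical cyclic peroxide synthesis; hydroperoxide anion should attack the unhindered C3 first, and the resulting hydroperoxide then closes the six-membered ring at C6. Both centres invert, turning the (3S,6S) precursor into the (3R,6R) trans-dioxane, and the isolated alkenes are inert to the nucleophilic oxidant.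

Step 25
Reactants: 34 tert-butyldimethyl(2-{(3R,6R)-6-[(2S,5R)-5-[(7Z,9E)-tetradeca-7,9,13-trien-1-yl]oxolan-2-yl]-1,2-dioxan-3-yl}ethoxy)silane
Product: 35 2-{(3R,6R)-6-[(2S,5R)-5-[(7Z,9E)-tetradeca-7,9,13-trien-1-yl]oxolan-2-yl]-1,2-dioxan-3-yl}ethan-1-ol
Conditions: HF·pyridine, pyridine, THF, 0 °C to rt
Reagents that add atoms: none
Why: Fluoride desilylation under buffered, non-basic conditions, chosen so that the peroxide is not exposed to base.

Step 26
Reactants: 35 2-{(3R,6R)-6-[(2S,5R)-5-[(7Z,9E)-tetradeca-7,9,13-trien-1-yl]oxolan-2-yl]-1,2-dioxan-3-yl}ethan-1-ol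
Product: 37 2-{(3R,6R)-6-[(2S,5R)-5-[(7Z,9E)-tetradeca-7,9,13-trien-1-yl]oxolan-2-yl]-1,2-dioxan-3-yl}acetic acid (target), via aldehyde 36 (not isolated)
Conditions: TEMPO (20 mol %), PhI(OAc)2, MeCN/pH 7 buffer, rt
Reagents that add atoms: water, O
Why: Oxoammonium-mediated oxidation of a primary alcohol through the aldehyde hydrate to the acid; the conditions are near neutral and non-reducing, so the O–O bond should survive and the β-peroxy aldehyde should not eliminate.

## Compound list

1 | dimethyl (2S)-2-hydroxybutanedioate (dimethyl L-malate) | COC(=O)C[C@H](O)C(=O)OC | starting material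
2 | methyl (3S)-3,4-dihydroxybutanoate | COC(=O)C[C@H](O)CO | intermediate
3 | methyl (3S)-4-{[tert-butyl(diphenyl)silyl]oxy}-3-hydroxybutanoate | COC(=O)C[C@H](O)CO[Si](c1ccccc1)(c1ccccc1)C(C)(C)C | intermediate
4 | methyl (3S)-3-(allyloxy)-4-{[tert-butyl(diphenyl)silyl]oxy}butanoate | COC(=O)C[C@H](OCC=C)CO[Si](c1ccccc1)(c1ccccc1)C(C)(C)C | intermediate
5 | (3S)-3-(allyloxy)-4-{[tert-butyl(diphenyl)silyl]oxy}butanoic acid | OC(=O)C[C@H](OCC=C)CO[Si](c1ccccc1)(c1ccccc1)C(C)(C)C | intermediate
6 | mixed anhydride of 5 with isobutyl hydrogen carbonate | CC(C)COC(=O)OC(=O)C[C@H](OCC=C)CO[Si](c1ccccc1)(c1ccccc1)C(C)(C)C | intermediate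
7 | (4S)-4-(allyloxy)-5-{[tert-butyl(diphenyl)silyl]oxy}-1-diazopentan-2-one | [N-]=[N+]=CC(=O)C[C@@H](CO[Si](c1ccccc1)(c1ccccc1)C(C)(C)C)OCC=C | intermediate
8 | (5S)-1-allyl-5-({[tert-butyl(diphenyl)silyl]oxy}methyl)-3-oxooxolan-1-ium-2-ide (cyclic oxonium ylide) | C=CC[O+]1[CH-]C(=O)C[C@H]1CO[Si](c2ccccc2)(c2ccccc2)C(C)(C)C | intermediate
9 | (2R,5S)-2-allyl-5-({[tert-butyl(diphenyl)silyl]oxy}methyl)oxolan-3-one | C=CC[C@@H]1C(=O)C[C@@H](CO[Si](c2ccccc2)(c2ccccc2)C(C)(C)C)O1 | intermediate
10 | (2R,5S)-2-allyl-5-({[tert-butyl(diphenyl)silyl]oxy}methyl)oxolan-3-ol, C3 epimers | C=CC[C@@H]1C(O)C[C@@H](CO[Si](c2ccccc2)(c2ccccc2)C(C)(C)C)O1 | intermediate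
11 | O-[(2R,5S)-2-allyl-5-({[tert-butyl(diphenyl)silyl]oxy}methyl)oxolan-3-yl] 1H-imidazole-1-carbothioate | C=CC[C@@H]1C(OC(=S)n2ccnc2)C[C@@H](CO[Si](c2ccccc2)(c2ccccc2)C(C)(C)C)O1 | intermediate
12 | tert-butyl{[(2S,5S)-5-allyloxolan-2-yl]methoxy}diphenylsilane | C=CC[C@@H]1CC[C@@H](CO[Si](c2ccccc2)(c2ccccc2)C(C)(C)C)O1 | intermediate
13 | 6-bromohex-1-ene | C=CCCCCBr | starting material
14 | {[(2S,5S)-5-(7-bromohept-2-en-1-yl)oxolan-2-yl]methoxy}(tert-butyl)diphenylsilane, E/Z | BrCCCCC=CC[C@@H]1CC[C@@H](CO[Si](c2ccccc2)(c2ccccc2)C(C)(C)C)O1 | intermediate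
15 | {[(2S,5R)-5-(7-bromoheptyl)oxolan-2-yl]methoxy}(tert-butyl)diphenylsilane | BrCCCCCCC[C@@H]1CC[C@@H](CO[Si](c2ccccc2)(c2ccccc2)C(C)(C)C)O1 | intermediate
16 | {7-[(2R,5S)-5-({[tert-butyl(diphenyl)silyl]oxy}methyl)oxolan-2-yl]heptyl}triphenylphosphonium bromide | [Br-].c1ccccc1[P+](c1ccccc1)(c1ccccc1)CCCCCCC[C@@H]1CC[C@@H](CO[Si](c2ccccc2)(c2ccccc2)C(C)(C)C)O1 | intermediate
17 | pent-4-enal | C=CCCC=O | starting material
18 | (2E)-hepta-2,6-dienal | C=CCC/C=C/C=O | intermediate
19 | phosphorus ylide of 16 | c1ccccc1P(c1ccccc1)(c1ccccc1)=CCCCCCC[C@@H]1CC[C@@H](CO[Si](c2ccccc2)(c2ccccc2)C(C)(C)C)O1 | intermediate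
20 | tert-butyl({(2S,5R)-5-[(7Z,9E)-tetradeca-7,9,13-trien-1-yl]oxolan-2-yl}methoxy)diphenylsilane | C=CCC/C=C/C=C\CCCCCC[C@@H]1CC[C@@H](CO[Si](c2ccccc2)(c2ccccc2)C(C)(C)C)O1 | intermediate
21 | {(2S,5R)-5-[(7Z,9E)-tetradeca-7,9,13-trien-1-yl]oxolan-2-yl}methanol | C=CCC/C=C/C=C\CCCCCC[C@@H]1CC[C@@H](CO)O1 | intermediate
22 | (2S,5R)-5-[(7Z,9E)-tetradeca-7,9,13-trien-1-yl]oxolane-2-carbaldehyde | C=CCC/C=C/C=C\CCCCCC[C@@H]1CC[C@@H](C=O)O1 | intermediate
23 | 3-{[tert-butyl(dimethyl)silyl]oxy}propanal | O=CCCO[Si](C)(C)C(C)(C)C | starting material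
24 | (3S)-1-{[tert-butyl(dimethyl)silyl]oxy}hex-5-en-3-ol | C=CC[C@H](O)CCO[Si](C)(C)C(C)(C)C | intermediate
25 | tert-butyldimethyl{[(3S)-3-(triethylsilyloxy)hex-5-en-1-yl]oxy}silane | C=CC[C@H](O[Si](CC)(CC)CC)CCO[Si](C)(C)C(C)(C)C | intermediate
26 | ozonide (1,2,4-trioxolane) of 25 | C1OOC(O1)C[C@H](O[Si](CC)(CC)CC)CCO[Si](C)(C)C(C)(C)C | intermediate
27 | (3S)-5-{[tert-butyl(dimethyl)silyl]oxy}-3-(triethylsilyloxy)pentan-1-ol | OCC[C@H](O[Si](CC)(CC)CC)CCO[Si](C)(C)C(C)(C)C | intermediate
28 | (3R)-1-bromo-5-{[tert-butyl(dimethyl)silyl]oxy}-3-(triethylsilyloxy)pentane | BrCC[C@H](O[Si](CC)(CC)CC)CCO[Si](C)(C)C(C)(C)C | intermediate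
29 | [(3R)-5-{[tert-butyl(dimethyl)silyl]oxy}-3-(triethylsilyloxy)pentyl]magnesium bromide | Br[Mg]CC[C@H](O[Si](CC)(CC)CC)CCO[Si](C)(C)C(C)(C)C | intermediate
30 | (1S,4S)-6-{[tert-butyl(dimethyl)silyl]oxy}-1-{(2S,5R)-5-[(7Z,9E)-tetradeca-7,9,13-trien-1-yl]oxolan-2-yl}-4-(triethylsilyloxy)hexan-1-ol | C=CCC/C=C/C=C\CCCCCC[C@@H]1CC[C@@H]([C@@H](O)CC[C@H](O[Si](CC)(CC)CC)CCO[Si](C)(C)C(C)(C)C)O1 | intermediate
31 | (1S,4S)-6-{[tert-butyl(dimethyl)silyl]oxy}-1-{(2S,5R)-5-[(7Z,9E)-tetradeca-7,9,13-trien-1-yl]oxolan-2-yl}hexane-1,4-diol | C=CCC/C=C/C=C\CCCCCC[C@@H]1CC[C@@H]([C@@H](O)CC[C@H](O)CCO[Si](C)(C)C(C)(C)C)O1 | intermediate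
32 | (1S,4S)-6-{[tert-butyl(dimethyl)silyl]oxy}-1-{(2S,5R)-5-[(7Z,9E)-tetradeca-7,9,13-trien-1-yl]oxolan-2-yl}hexane-1,4-diyl dimethanesulfonate | C=CCC/C=C/C=C\CCCCCC[C@@H]1CC[C@@H]([C@@H](OS(C)(=O)=O)CC[C@H](OS(C)(=O)=O)CCO[Si](C)(C)C(C)(C)C)O1 | intermediate
33 | (1S,4R)-6-{[tert-butyl(dimethyl)silyl]oxy}-4-hydroperoxy-1-{(2S,5R)-5-[(7Z,9E)-tetradeca-7,9,13-trien-1-yl]oxolan-2-yl}hexyl methanesulfonate | C=CCC/C=C/C=C\CCCCCC[C@@H]1CC[C@@H]([C@@H](OS(C)(=O)=O)CC[C@@H](OO)CCO[Si](C)(C)C(C)(C)C)O1 | intermediate
34 | tert-butyldimethyl(2-{(3R,6R)-6-[(2S,5R)-5-[(7Z,9E)-tetradeca-7,9,13-trien-1-yl]oxolan-2-yl]-1,2-dioxan-3-yl}ethoxy)silane | C=CCC/C=C/C=C\CCCCCC[C@@H]1CC[C@@H]([C@H]2CC[C@H](CCO[Si](C)(C)C(C)(C)C)OO2)O1 | intermediate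
35 | 2-{(3R,6R)-6-[(2S,5R)-5-[(7Z,9E)-tetradeca-7,9,13-trien-1-yl]oxolan-2-yl]-1,2-dioxan-3-yl}ethan-1-ol | C=CCC/C=C/C=C\CCCCCC[C@@H]1CC[C@@H]([C@H]2CC[C@H](CCO)OO2)O1 | intermediate
36 | {(3R,6R)-6-[(2S,5R)-5-[(7Z,9E)-tetradeca-7,9,13-trien-1-yl]oxolan-2-yl]-1,2-dioxan-3-yl}acetaldehyde | C=CCC/C=C/C=C\CCCCCC[C@@H]1CC[C@@H]([C@H]2CC[C@H](CC=O)OO2)O1 | intermediate
37 | 2-{(3R,6R)-6-[(2S,5R)-5-[(7Z,9E)-tetradeca-7,9,13-trien-1-yl]oxolan-2-yl]-1,2-dioxan-3-yl}acetic acid | C=CCC/C=C/C=C\CCCCCC[C@@H]1CC[C@@H]([C@H]2CC[C@H](CC(=O)O)OO2)O1 | target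

## Step count and least certain steps

Total: 26 steps. Longest linear sequence: 21 steps from 1 (steps 1–12, 14–16, 21–26). Steps 13 and 17–20 are side branches.

**Step 6 (key step).** The copper carbenoid may insert into the activated C6–H bond or cyclopropanate the allyl alkene instead of being captured by the ether oxygen. The ylide may also undergo a [1,2]-shift, and trans selectivity may erode if the rearrangement is slow relative to inversion at the oxonium oxygen. The fallback sets out from 3 and returns at 12, bypassing 4–11, and makes the O–C10 and C10–C11 bonds by oxocarbenium chemistry: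
- Silylation of 3 (Et3SiCl, imidazole) should give methyl (3S)-4-{[tert-butyl(diphenyl)silyl]oxy}-3-(triethylsilyloxy)butanoate F1.
- Reduction with i-Bu2AlH at −78 °C should give (3S)-4-{[tert-butyl(diphenyl)silyl]oxy}-3-(triethylsilyloxy)butanal F2.
- Methoxymethylenation with Ph3P=CHOMe should give the enol ether tert-butyl{[(2S)-5-methoxy-2-(triethylsilyloxy)pent-4-en-1-yl]oxy}diphenylsilane F3.
- PPTS in MeOH should remove the triethylsilyl group and close the mixed acetal tert-butyl{[(2S)-5-methoxyoxolan-2-yl]methoxy}diphenylsilane F4.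
- Allyltrimethylsilane with BF3·OEt2 at −78 °C should give 12 together with its cis isomer, which has to be separated. The expected selectivity is lower than that of the ylide shift, but no deoxygenation is needed.

**Step 24.** E2 elimination of either mesylate may compete, substitution at C6 next to the ring oxygen may be slow, and the product may fragment under base through loss of the C3 or C6 hydrogen. The fallback sets out from 30 and returns at 33, separating the two C–O bond formations and keeping the first one base-free: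
- Mesylation of the free C6 hydroxyl of 30 should give (1S,4S)-6-{[tert-butyl(dimethyl)silyl]oxy}-1-{(2S,5R)-5-[(7Z,9E)-tetradeca-7,9,13-trien-1-yl]oxolan-2-yl}-4-(triethylsilyloxy)hexyl methanesulfonate F5.
- PPTS in MeOH should give the C3 alcohol, the 4-hydroxy analogue of F5, F6.
- Tf2O and 2,6-lutidine at −78 °C should give the C3 triflate of F6, F7, which is treated at once with anhydrous ethereal H2O2 to give 33 by inversion without added base.
- Isolated 33 is then closed to 34 in a separate operation with CsOH in DMF or with Ag2O.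

**Step 21.** Facial selectivity may be poor if the magnesium chelate is incomplete (competition from ether solvent). Wurtz coupling may occur during Grignard formation, and the aldehyde may epimerise at C7. The fallback sets out from crude 30 containing its C6 epimer, (1R,4S)-6-{[tert-butyl(dimethyl)silyl]oxy}-1-{(2S,5R)-5-[(7Z,9E)-tetradeca-7,9,13-trien-1-yl]oxolan-2-yl}-4-(triethylsilyloxy)hexan-1-ol F8, and returns at 30:
- Dess–Martin oxidation of the mixture should give the single ketone (4S)-6-{[tert-butyl(dimethyl)silyl]oxy}-1-{(2S,5R)-5-[(7Z,9E)-tetradeca-7,9,13-trien-1-yl]oxolan-2-yl}-4-(triethylsilyloxy)hexan-1-one F9.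
- Felkin–Anh reduction with LiBH(s-Bu)3 in THF at −78 °C, with hydride anti to the ring C–O bond, should give the threo alcohol 30.

**Step 11 (with step 10).** Hydrogenolysis of the primary C–Br bond may accompany alkene reduction, and the statistical cross-metathesis may consume 12 by homodimerisation. The fallback sets out from 12 and returns at 15, carrying C17 as an alcohol:
- Cross-metathesis of 12 with hex-5-en-1-ol under the conditions of step 10 should give 7-[(2S,5S)-5-({[tert-butyl(diphenyl)silyl]oxy}methyl)oxolan-2-yl]hept-5-en-1-ol F10.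
- Hydrogenation over PtO2 should give 7-[(2R,5S)-5-({[tert-butyl(diphenyl)silyl]oxy}methyl)oxolan-2-yl]heptan-1-ol F11.
- Appel bromination (CBr4, PPh3) should give 15, at the cost of one extra step.

## Further compounds

F1 | step 6 | methyl (3S)-4-{[tert-butyl(diphenyl)silyl]oxy}-3-(triethylsilyloxy)butanoate | COC(=O)C[C@H](O[Si](CC)(CC)CC)CO[Si](c1ccccc1)(c1ccccc1)C(C)(C)C
F2 | step 6 | (3S)-4-{[tert-butyl(diphenyl)silyl]oxy}-3-(triethylsilyloxy)butanal | O=CC[C@H](O[Si](CC)(CC)CC)CO[Si](c1ccccc1)(c1ccccc1)C(C)(C)C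
F3 | step 6 | tert-butyl{[(2S)-5-methoxy-2-(triethylsilyloxy)pent-4-en-1-yl]oxy}diphenylsilane, E/Z | COC=CC[C@H](O[Si](CC)(CC)CC)CO[Si](c1ccccc1)(c1ccccc1)C(C)(C)C
F4 | step 6 | tert-butyl{[(2S)-5-methoxyoxolan-2-yl]methoxy}diphenylsilane, anomers | COC1CC[C@@H](CO[Si](c2ccccc2)(c2ccccc2)C(C)(C)C)O1
F5 | step 24 | (1S,4S)-6-{[tert-butyl(dimethyl)silyl]oxy}-1-{(2S,5R)-5-[(7Z,9E)-tetradeca-7,9,13-trien-1-yl]oxolan-2-yl}-4-(triethylsilyloxy)hexyl methanesulfonate | C=CCC/C=C/C=C\CCCCCC[C@@H]1CC[C@@H]([C@@H](OS(C)(=O)=O)CC[C@H](O[Si](CC)(CC)CC)CCO[Si](C)(C)C(C)(C)C)O1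
F6 | step 24 | (1S,4S)-6-{[tert-butyl(dimethyl)silyl]oxy}-4-hydroxy-1-{(2S,5R)-5-[(7Z,9E)-tetradeca-7,9,13-trien-1-yl]oxolan-2-yl}hexyl methanesulfonate | C=CCC/C=C/C=C\CCCCCC[C@@H]1CC[C@@H]([C@@H](OS(C)(=O)=O)CC[C@H](O)CCO[Si](C)(C)C(C)(C)C)O1
F7 | step 24 | (1S,4S)-6-{[tert-butyl(dimethyl)silyl]oxy}-1-{(2S,5R)-5-[(7Z,9E)-tetradeca-7,9,13-trien-1-yl]oxolan-2-yl}-4-{[(trifluoromethyl)sulfonyl]oxy}hexyl methanesulfonate | C=CCC/C=C/C=C\CCCCCC[C@@H]1CC[C@@H]([C@@H](OS(C)(=O)=O)CC[C@H](OS(=O)(=O)C(F)(F)F)CCO[Si](C)(C)C(C)(C)C)O1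
F8 | step 21 | (1R,4S)-6-{[tert-butyl(dimethyl)silyl]oxy}-1-{(2S,5R)-5-[(7Z,9E)-tetradeca-7,9,13-trien-1-yl]oxolan-2-yl}-4-(triethylsilyloxy)hexan-1-ol | C=CCC/C=C/C=C\CCCCCC[C@@H]1CC[C@@H]([C@H](O)CC[C@H](O[Si](CC)(CC)CC)CCO[Si](C)(C)C(C)(C)C)O1
F9 | step 21 | (4S)-6-{[tert-butyl(dimethyl)silyl]oxy}-1-{(2S,5R)-5-[(7Z,9E)-tetradeca-7,9,13-trien-1-yl]oxolan-2-yl}-4-(triethylsilyloxy)hexan-1-one | C=CCC/C=C/C=C\CCCCCC[C@@H]1CC[C@@H](C(=O)CC[C@H](O[Si](CC)(CC)CC)CCO[Si](C)(C)C(C)(C)C)O1
F10 | step 11 | 7-[(2S,5S)-5-({[tert-butyl(diphenyl)silyl]oxy}methyl)oxolan-2-yl]hept-5-en-1-ol, E/Z | OCCCCC=CC[C@@H]1CC[C@@H](CO[Si](c2ccccc2)(c2ccccc2)C(C)(C)C)O1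
F11 | step 11 | 7-[(2R,5S)-5-({[tert-butyl(diphenyl)silyl]oxy}methyl)oxolan-2-yl]heptan-1-ol | OCCCCCCC[C@@H]1CC[C@@H](CO[Si](c2ccccc2)(c2ccccc2)C(C)(C)C)O1
A1 | alternative 1 | C1 tert-butyldimethylsilyl ether carrying the complete ring system and side chain (identical with 34) | C=CCC/C=C/C=C\CCCCCC[C@@H]1CC[C@@H]([C@H]2CC[C@H](CCO[Si](C)(C)C(C)(C)C)OO2)O1
A2 | alternative 1 | (3S,6S)-3,6-bis(methanesulfonate) with the C1 silyl ether (identical with 32) | C=CCC/C=C/C=C\CCCCCC[C@@H]1CC[C@@H]([C@@H](OS(C)(=O)=O)CC[C@H](OS(C)(=O)=O)CCO[Si](C)(C)C(C)(C)C)O1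
A3 | alternative 2 | cyclic diisopropylsilylene ether of the (Z)-C4=C5 ene-3,6-diol, C1 pivalate, C17 silyl ether | CC(C)(C)[Si](c1ccccc1)(c1ccccc1)OCCCCCCC[C@@H]1CC[C@@H]([C@@H]2C=C[C@@H](CCOC(=O)C(C)(C)C)O[Si](C(C)C)(C(C)C)O2)O1
A4 | alternative 2 | acyclic diisopropylsilylene bis(allylic ether) joining the C1–C4 and C5–C17 halves | CC(C)(C)[Si](c1ccccc1)(c1ccccc1)OCCCCCCC[C@@H]1CC[C@@H]([C@H](C=C)O[Si](C(C)C)(C(C)C)O[C@@H](C=C)CCOC(=O)C(C)(C)C)O1
A5 | alternative 3 | tetrahydrofuran lactol (C7–C10) with the C6 silyl ether and free C3 aldehyde, lactol carbon as a mixture | OC1CC[C@@H]([C@@H](O[Si](C)(C)C(C)(C)C)CCC=O)O1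
A6 | alternative 3 | (1S,2S)-2-{[tert-butyl(dimethyl)silyl]oxy}cyclooct-5-en-1-ol | O[C@H]1CC/C=C\CC[C@@H]1O[Si](C)(C)C(C)(C)C
A7 | alternative 3 | cycloocta-1,5-diene | C1=CCCC=CCC1
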